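**Numbering used throughout:** 1 dimethyl (2-oxoheptyl)phosphonate; 2 acetaldehyde; 3 (E)-non-2-en-4-one; 4 14-methoxy-14-oxotetradecanoic acid; 5 methyl 14-chloro-14-oxotetradecanoate; 6 phosphonium chloride (not isolated); 7 phosphorus ylide (not isolated); 8 methyl 13-(3-methyl-5-pentylfuran-2-yl)tridecanoate; 9 the target, 13-(3-methyl-5-pentylfuran-2-yl)tridecanoic acid.

**Remark on the chemistry:** the half ester 4 is taken as a purchasable compound. The target has no stereocentre and no configured double bond, so nothing has to be assigned.

## Analysis of the target

Target 9 is a furan fatty acid. Its ring (O1, C2, C3, C4, C5) carries a 12-carboxydodecyl chain at C2, a methyl group at C3, hydrogen at C4 and an n-pentyl group at C5. Read along the backbone, it is docosanoic acid in which C14 and C17 are bridged by oxygen and C15 bears the methyl branch. There is no stereogenic element, so the problem is one of constitution only. The 2,3,5-pattern must be fixed without ambiguity, because an isomer with the methyl group at C4, or with the two side chains exchanged, would have the same formula and nearly the same polarity as 9. The 2,3,5-trialkylfuran is electron-rich: it is protonated at the ring and opened or oligomerised by strong acid, it autoxidises, and it is consumed quickly by singlet oxygen and by electrophiles. The carboxylic acid has to be masked whenever acylating agents or strong bases are present. The feature used here is that C2 is an enol ether carbon, which is what an ester carbonyl carbon becomes on Wittig olefination. C2 and its chain together are therefore the fourteen carbons of tetradecanedioic acid (available as half ester 4), and O1–C2 is a latent ester bond. The remaining ring atoms O1, C5 (with pentyl), C4 and C3 (with methyl) are the O=C–C=C unit of enone 3. The difficulty is not complexity but economy and regiocontrol: twelve methylene groups offer no handle, and the positions C2/C5 and C3/C4 differ too little for a late regioselective reaction to be trusted.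

## Retrosynthetic reasoning

**9 to 8.** The acyl–oxygen bond of a methyl ester is cut. The acid is unmasked last because the key step uses an acid chloride, a nucleophilic phosphine and a strong amide base, all of which a free carboxyl group would consume. The forward reaction only has to hydrolyse an unhindered ester without exposing the furan to strong acid.

**8 to 7 (and its salt 6).** The ring bond C2=C3 is cut in the Wittig sense: C3, with its methyl group, becomes an ylide carbon, and C2 becomes the carbonyl carbon of an enol ester. This bond is chosen over the C–O bonds because cutting it puts C2 at the ester level and so turns the whole carboxyalkyl chain into a diacid derivative. It also divides the molecule into two halves of similar size. The forward reaction must olefinate an ester carbonyl through a five-membered transition state, and the ring becomes aromatic as soon as the P=O bond forms. Closing the same bond by reductive coupling of two carbonyl groups (McMurry type, low-valent titanium) would leave a ketone oxygen next to the enol ester. A 1,5-acyl shift between the two oxygens could then exchange methyl and pentyl; phosphorus on C3 rules this out.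

**6 to 3 and 5.** Two bonds are cut: O1–C2, which is an ordinary acyl–oxygen bond, and the P–C3 bond. In the forward direction a trialkylphosphine adds to the β-carbon of 3 and the enolate oxygen is acylated by 5. The polarity of 3 decides the regiochemistry completely: phosphorus can only end up on the methyl-bearing carbon and the acyl group only on the oxygen next to the pentyl-bearing carbon.

**5 to 4.** The C–Cl bond is cut. The forward reaction is a routine activation of the free carboxyl group of 4 beside its methyl ester.

**3 to 1 and 2.** The C=C bond of the enone is cut in the Horner–Wadsworth–Emmons sense. This gives 3 in one step from a ketophosphonate and a two-carbon aldehyde. The double-bond geometry is not carried into the target.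

## Alternatives that were turned down

**Alternative 1:** the textbook disconnection of both C–O bonds (O1–C2 and O1–C5). The forward key step is a Paal–Knorr cyclodehydration of 15-methyl-14,17-dioxodocosanoic acid A1 (or of its methyl ester, which is F2 in the fallback for step 3).
- In A1 every carbon–carbon bond of 9 is already in place, so the key step only removes water.
- The real work, the C14–C15 bond, needs an acyl-anion equivalent on a long-chain aldehyde, which costs extra redox steps from the diacid.
- The closure exposes the acid-sensitive product to acid and heat, and the C15 stereocentre is made only to be destroyed.
- It is the route most chemists would draw first, and it is longer than the chosen one. It is kept only as a safety net.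

**Alternative 2:** the biomimetic disconnection of O1–C2 and O1–C5 to dioxygen and methyl (14E,16E)-15-methyldocosa-14,16-dienoate A2. The forward key step is a [4+2] photooxygenation of A2 to the cis-endoperoxide A3 (methyl 13-(cis-4-methyl-6-pentyl-3,6-dihydro-1,2-dioxin-3-yl)tridecanoate), followed by Kornblum–DeLaMare rearrangement and dehydration to 8.
- The trisubstituted C14=C15 double bond has allylic hydrogens on three sides, so the Schenck ene reaction should compete with the cycloaddition.
- Furan 8 reacts with singlet oxygen faster than A2 does, so the two operations cannot be merged.
- A2 already holds all carbons of the target and needs a stereocontrolled union of two alkenyl partners, each made in several steps. The route would be about twice as long, and its key step adds a single oxygen atom.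

**Alternative 3:** disconnection of the exocyclic bond between C2 and the chain. The forward key step is lithiation of 4-methyl-2-pentylfuran A4 at its free α-position and alkylation with a thirteen-carbon ω-bromo electrophile carrying a masked carboxyl group.
- The ring is bought rather than built. A4 is not a commodity, and making it from 3-methylfuran A5 needs a metalation that does not distinguish the two α-positions cleanly, which brings back the inseparable-isomer problem.
- Alkylation of a furyllithium with a long primary bromide is slow and competes with elimination.
- The ester function does not survive the organolithium, so the carboxyl group must be carried as a protected alcohol and oxidised at the end in the presence of the oxidation-sensitive furan.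

Key step: step 3

## Route

Step 1
Reactants: 1 dimethyl (2-oxoheptyl)phosphonate; 2 acetaldehyde
Product: 3 (E)-non-2-en-4-one
Conditions: NaH (1.05 equiv), THF, 0 °C; then 2 (3 equiv), 0 °C to rt
Reagents that add atoms: none
Why: Horner–Wadsworth–Emmons olefination; the stabilised ketophosphonate anion is too weak a base to enolise acetaldehyde appreciably and should give the E-enone, whose geometry is erased in step 3 anyway.

Step 2
Reactants: 4 14-methoxy-14-oxotetradecanoic acid
Product: 5 methyl 14-chloro-14-oxotetradecanoate
Conditions: (COCl)2 (1.5 equiv), DMF (cat.), CH2Cl2, 0 °C to rt; evaporation and co-evaporation with toluene
Reagents that add atoms: oxalyl chloride, O=C(Cl)C(Cl)=O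
Why: Acid chloride formation through the Vilsmeier-type chloroiminium ion; the methyl ester is inert and the by-products are gases, and HCl must be removed completely because a phosphonium hydrochloride would divert enone 3 in step 3.

Step 3
Reactants: 3 (E)-non-2-en-4-one; 5 methyl 14-chloro-14-oxotetradecanoate
Product: 8 methyl 13-(3-methyl-5-pentylfuran-2-yl)tridecanoate, via phosphonium chloride 6 (not isolated), via phosphorus ylide 7 (not isolated)
Conditions: 3 (1.2 equiv), PBu3 (1.2 equiv), 5 (1.0 equiv), THF, argon, 0 °C to rt; then NaN(SiMe3)2 (1.05 equiv), −40 °C to rt, then 50 °C if needed
Reagents that add atoms: none
Why: Proposed new method: phosphine conjugate addition to an enone, O-acylation of the enolate by an acid chloride and intramolecular Wittig olefination of the enol ester carbonyl is an established furan synthesis for doubly activated or aryl-substituted Michael acceptors (and, in the benzo series, for (2-acyloxybenzyl)phosphonium salts), but it has not been shown for a plain β-alkyl enone such as 3 with no second acceptor group; the closest known reactions of such enones are phosphoniosilylation and Rauhut–Currier chemistry, which show that a trialkylphosphine adds to the β-carbon and that the enolate can be trapped at oxygen. PBu3 should add reversibly to C2 of 3 (the future furan C3), and acylation of the enolate oxygen by 5 (free or as its acylphosphonium form) removes the adduct from the equilibrium as salt 6; NaN(SiMe3)2 then takes the allylic proton next to phosphorus, a stronger base than the usual tertiary amine being chosen because this non-benzylic P-trialkyl phosphonium ion is a weaker acid. Ylide 7 attacks the enol ester carbonyl and the oxaphosphetane collapses with loss of Bu3P=O. The furan ring is closed at the C2–C3 bond by a 5-exo-trig attack of the ylide carbon on the C=O group, and the cycloreversion turns this bond into the ring double bond, so the ring is aromatic as soon as phosphorus leaves. No stereocentre is created; the racemic centre of 6 and the enol ester geometry vanish in the furan. Regiochemistry is fixed by the polarity of 3 (phosphorus only on the methyl-bearing carbon, acyl only on the oxygen beside the pentyl-bearing carbon), and since no second carbonyl group flanks the enol ester, no acyl shift can exchange methyl and pentyl. O- over C-acylation is expected for a charge-separated enolate and a hard acyl chloride; the geometry needed for closure (oxygen cis to the phosphorus-bearing carbon) is favoured by P+/O− attraction in the adduct, and allyl-type delocalisation in 7 lowers the barrier to rotation so that the other geometry can still reach the reactive form. Olefination should win over acyl transfer from the betaine because a ketone enolate is a poorer leaving group than the phenoxide of the benzofuran case, and the remote methyl ester is less electrophilic and cannot reach the ylide through a small ring.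

Step 4
Reactants: 8 methyl 13-(3-methyl-5-pentylfuran-2-yl)tridecanoate
Product: 9 13-(3-methyl-5-pentylfuran-2-yl)tridecanoic acid
Conditions: LiOH·H2O (3 equiv), THF/MeOH/H2O, rt, argon; then 1 M HCl to pH 4 at 0 °C, extraction
Reagents that add atoms: lithium hydroxide, [Li+].[OH-]
Why: Saponification (acyl–oxygen cleavage) of an unhindered methyl ester; the trialkylfuran is inert to hydroxide, and the brief, cold acidification to pH 4 under argon is chosen to avoid ring protonation and autoxidation.

## Compound list

1 | dimethyl (2-oxoheptyl)phosphonate | CCCCCC(=O)CP(=O)(OC)OC | starting material
2 | acetaldehyde | CC=O | starting material
3 | (E)-non-2-en-4-one | C/C=C/C(=O)CCCCC | intermediate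
4 | 14-methoxy-14-oxotetradecanoic acid (monomethyl tetradecanedioate) | COC(=O)CCCCCCCCCCCCC(=O)O | starting material
5 | methyl 14-chloro-14-oxotetradecanoate | COC(=O)CCCCCCCCCCCCC(Cl)=O | intermediate
6 | tributyl[(3Z)-4-[(14-methoxy-14-oxotetradecanoyl)oxy]non-3-en-2-yl]phosphonium chloride (racemic) | CCCC[P+](CCCC)(CCCC)C(C)/C=C(/CCCCC)OC(=O)CCCCCCCCCCCCC(=O)OC.[Cl-] | intermediate
7 | methyl (3Z)-2-(tributylphosphoranylidene)non-3-en-4-yl tetradecanedioate | CCCCP(CCCC)(CCCC)=C(C)/C=C(/CCCCC)OC(=O)CCCCCCCCCCCCC(=O)OC | intermediate
8 | methyl 13-(3-methyl-5-pentylfuran-2-yl)tridecanoate | CCCCCc1cc(C)c(CCCCCCCCCCCCC(=O)OC)o1 | intermediate
9 | 13-(3-methyl-5-pentylfuran-2-yl)tridecanoic acid | CCCCCc1cc(C)c(CCCCCCCCCCCCC(=O)O)o1 | target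

## Step count and least certain steps

Total step count: 4. Longest linear sequence: 3 (steps 2, 3 and 4 from 4; equally steps 1, 3 and 4 from 1 and 2).

**Step 3 (key step, Proposed new method).** The most likely failure is that salt 6 does not build up. Three processes could cause this: phosphine addition to a β-methyl enone is reversible and unfavourable, the phosphine can be held back as the acylphosphonium ion of 5, and chloride can reverse the O-acylation. At the ylide stage, acyl transfer from the betaine or deprotonation next to the enol ester carbonyl (with loss of a ketene) could compete with olefination. The fallback gives up ring closure at carbon and uses known chemistry only. It sets out from acid chloride 5 and enone 3 and comes back to the route at 8. Rosenmund reduction of 5 (H2, Pd/BaSO4, 2,6-lutidine, THF) would give methyl 14-oxotetradecanoate F1. A Stetter reaction of F1 with 3 (3-benzyl-5-(2-hydroxyethyl)-4-methylthiazolium chloride cat., Et3N, EtOH, 75 °C) would deliver the acyl-anion equivalent to the β-carbon of 3 and give methyl 15-methyl-14,17-dioxodocosanoate F2 (racemic). Paal–Knorr cyclodehydration of F2 (p-toluenesulfonic acid cat., toluene, 80 °C, removal of water) would then close both C–O bonds to give 8.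

**Step 1.** Acetaldehyde may be lost by evaporation or self-aldolisation before it is olefinated, and the phosphonate anion may add in conjugate fashion to the product enone. The fallback replaces olefination by aldol addition and dehydration. It sets out from 2 and comes back at 3. The kinetic lithium enolate of heptan-2-one (LiN(iPr)2, THF, −78 °C, deprotonation at the methyl group) would be added to 2 to give 2-hydroxynonan-4-one F3 (racemic). Acid-catalysed dehydration of F3 (p-toluenesulfonic acid cat., toluene, 60 °C) would give 3.

**Step 4.** Ring protonation with opening or oligomerisation during acidification, and autoxidation of the free furan acid on handling, are the likely losses. The fallback changes the bond that is broken, from acyl–oxygen to alkyl–oxygen. It sets out from 8 and comes back at 9. S_N2 demethylation with LiI in pyridine at reflux would give lithium 13-(3-methyl-5-pentylfuran-2-yl)tridecanoate F4, which would be protonated with a pH 5 buffer to give 9 without strong aqueous acid or base.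

## Further compounds

F1 | step 3 | methyl 14-oxotetradecanoate | COC(=O)CCCCCCCCCCCCC=O
F2 | step 3 | methyl 15-methyl-14,17-dioxodocosanoate (racemic) | CCCCCC(=O)CC(C)C(=O)CCCCCCCCCCCCC(=O)OC
F3 | step 1 | 2-hydroxynonan-4-one (racemic) | CC(O)CC(=O)CCCCC
F4 | step 4 | lithium 13-(3-methyl-5-pentylfuran-2-yl)tridecanoate | [Li+].[O-]C(=O)CCCCCCCCCCCCc1oc(CCCCC)cc1C
A1 | alternative 1 | 15-methyl-14,17-dioxodocosanoic acid (racemic) | CCCCCC(=O)CC(C)C(=O)CCCCCCCCCCCCC(=O)O
A2 | alternative 2 | methyl (14E,16E)-15-methyldocosa-14,16-dienoate | CCCCC/C=C/C(C)=C/CCCCCCCCCCCCC(=O)OC
A3 | alternative 2 | methyl 13-(cis-4-methyl-6-pentyl-3,6-dihydro-1,2-dioxin-3-yl)tridecanoate (racemic, one enantiomer drawn) | CCCCC[C@@H]1OO[C@H](CCCCCCCCCCCCC(=O)OC)C(C)=C1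
A4 | alternative 3 | 4-methyl-2-pentylfuran | CCCCCc1cc(C)co1
A5 | alternative 3 | 3-methylfuran | Cc1ccoc1
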